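## Structural features

Target 16 is a 2-hydroxybenzophenone with three benzene rings, no other ring and no stereocentre. Ring A is 1,2,4,5-tetrasubstituted: OMe on C1, OH on C3, the ketone carbon C7 on C4 and a saturated chain Ca–Cb–Cc on C6. C7 is bonded to ring B and Cc to ring C, both 4-hydroxyphenyl. The two ring A oxygens are meta to each other, C1–O beside the chain carbon C6 and C3–O beside the acyl carbon C4, so ring A is a resorcinol carrying a carbon substituent para to each oxygen. The only stereocentres in the plan (a carbinol carbon and C2 of a chroman) are transient, racemic and erased. The fragile points are the electron-rich diaryl ketone, which is exposed whenever a benzylic C–O bond is cleaved reductively, the acid-sensitive ortho-hydroxybenzyl alcohol stage, and the acid-labile MOM acetals. Four oxygens must end as one methyl ether and three phenols of different character: C3–OH hydrogen-bonded to C7=O, the ring B hydroxyl a vinylogous acid, the ring C hydroxyl an ordinary phenol. The real difficulty is therefore regiochemistry and oxygen differentiation: an unfunctionalised three-carbon chain and an aroyl group on defined carbons of ring A, and methylation of C1–O only. The key step uses the sequence O–C1=C6–Ca–Cb–Cc, which is the O1–C8a–C4a–C4–C3–C2 pattern of a 2-arylchroman: an ortho-quinone methide across C1/C6/Ca and a 4-oxygenated styrene supplying Cb, Cc and ring C build the chain while the C1 oxygen is held in the ring.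

## Logic of the disconnections

16 ⇒ 15. Cut: the three O–CH2 acetal bonds on C3–O, on ring B and on ring C. All three phenols are released together in the last step, so no earlier intermediate carries competing acidic hydroxyls and 15 has one kind of protecting group. The forward step must cleave acetals without touching the C1 methyl ether or the ketone and must trap the released one-carbon unit.

15 ⇒ 14. Cut: the O–CH3 bond at C1. In 14 the C1 hydroxyl is the only free one, so the methylation site is fixed by constitution and not by relative acidity. The forward step is a plain O-alkylation.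

14 ⇒ 13. Retrosynthetically the C1 oxygen is joined to Cc; forward, the O–Cc bond of 13 is cleaved by hydrogen. The open chain becomes a ring that a cycloaddition can make, and the C1 oxygen is distinguished from all others because it alone is tied up. The forward step must cleave the benzylic C–O bond faster than C7=O is reduced; the stereocentre disappears, so no stereocontrol is needed.

13 ⇒ 11 + 3 (through 12). Cuts: Ca–Cb and O–Cc, the two ring bonds of the dihydropyran. This is the strategic cut: ring C and two of the three chain carbons come from 3, and ring A needs only a one-carbon handle ortho to a free hydroxyl. The forward step needs 12 to be generated without acid (MOM groups, cationic polymerisation of 3) and to add with the 2-aryl orientation. The C3 oxygen of 11 is kept as a MOM ether and not as a free hydroxyl: a free hydroxyl there would call for ring A protecting groups removable beside the ring B MOM ether and would allow a para-quinone methide tautomer.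

11 ⇒ 10. Cut: the two Si–O bonds on C1–O and Ca–O. The silyl ethers mask exactly the two hydroxyls the key step needs and leave together with fluoride, to which MOM ethers are inert. The forward step must not leave the product in basic solution.

10 ⇒ 9. Change of oxidation level at C7 (ketone from carbinol). The carbinol comes from 2, which is needed anyway for 3. The forward oxidation requires that Ca–O be masked, because a free primary benzylic alcohol would be oxidised as well.

9 ⇒ 7 + 2 (through 8). Cut: C4–C7. The bromine of 7 marks C4, so the bond forms only there, and ring B with C7 arrives in one piece. The forward step needs bromine–lithium exchange without silyl migration; the aryl silyl ether is para to the metalated carbon and the ortho group is a MOM ether, so no migration path exists.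

7 ⇒ 6 ⇒ 5 ⇒ 4. No skeletal bond is cut: Ca is the formyl carbon of 4 and the C4 bromine is already in place. C3–O is capped first, the aldehyde is reduced, and both remaining hydroxyls are silylated. The demand is site-selective alkylation of the hydroxyl para to the formyl group over the hydrogen-bonded ortho hydroxyl.

3 ⇒ 2 ⇒ 1. Cut: the Cb=Cc double bond (methylenation), then the acetal O–C bond. 2 serves twice, as the ring B electrophile and as the source of 3. The forward steps are routine.

## Other disconnections considered

Alternative 1: The cut is on both sides of C7 (C4–C7 and C7–ring B), with C7 arriving as a one-carbon carbonyl unit in a three-component carbonylative Suzuki–Miyaura coupling. Zerovalent palladium would insert into the C4–I bond of 1-(benzyloxy)-4-{3-[4-(benzyloxy)phenyl]propyl}-2-iodo-5-methoxybenzene A2, take up the carbonyl unit, transmetalate with [4-(benzyloxy)phenyl]boronic acid A3 and eliminate to the tribenzyl ether A1; no ring is closed.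
- In its favour: C7 enters at the ketone oxidation level (no carbinol, oxidation or organolithium) and the methyl ether is already in place, so no late methylation is needed. On these points it is the better plan. It makes two skeletal bonds in one operation, equal to the chosen key step.
- Against it: A2 must already carry the whole Ca–Cb–Cc chain, two differentiated oxygens and a regioselectively placed iodine, so the chain needs separate C–C chemistry first. Direct biaryl coupling without carbonyl uptake competes for an electron-rich ortho-alkoxy aryl iodide, and a toxic gas under pressure is needed. Final hydrogenolysis of three benzyl ethers meets the same ketone-reduction hazard as step 10 (equal).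
- Comparison: structurally the chosen plan creates the chain and the oxygen pattern in one cycloaddition, while this one joins finished pieces. Mechanistically both are well understood, one catalytic, one thermal. The coupling and deprotection are short, but making A2 should bring the total to about that of the chosen route or more.

Alternative 2: The cut is inside ring A at C1–C2, after ring A is taken back to the cyclohexane-1,3-dione A4. Forward, methyl 4-[4-(benzyloxy)benzoyl]-2-{3-[4-(benzyloxy)phenyl]propyl}-5-oxohexanoate A5 would undergo an intramolecular Claisen (Dieckmann-type) condensation, the terminal acetyl enolate carbon C2 attacking the ester carbonyl C1. A4 would then be dehydrogenated, methylated at C1–O and debenzylated.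
- In its favour: the ring A pattern is dictated by acyclic connectivity, no haloarene or organometallic is needed, the chain enters by ordinary enolate alkylation, and the condensation is driven by the stabilised enolate of the product. In regiochemical certainty it equals the chosen plan, which inherits its pattern from 4.
- Against it: in A5 the methine C4 between the two ketone carbonyls is by far the most acidic site, so ring closure must go through the less populated terminal enolate or a dianion, with retro-Claisen cleavage of the 1,3-diketone competing. A4 still needs an oxidation to the aromatic level beside benzyl ethers, then a chelation-guided choice between C1–O and C3–O, where the chosen plan has a single free hydroxyl. A5 itself needs several C–C bond-forming steps.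
- Comparison: structurally it builds ring A, which the chosen plan buys. Mechanistically it is ionic and reversible, against a cycloaddition made irreversible by rearomatisation. Step economy is judged worse (assembly of A5, cyclisation, aromatisation, methylation, deprotection).

Alternative 3: The cut is at C3–C4 and C5–C6 of ring A. Forward, the chain-bearing diene ({7-[4-(benzyloxy)phenyl]-1,3-dimethoxyhepta-1,3-dien-1-yl}oxy)trimethylsilane A7 would add to the ynone 1-[4-(benzyloxy)phenyl]prop-2-yn-1-one A8 in a Diels–Alder reaction, its nucleophilic terminus bonding to the alkyne terminus. Elimination of the methoxy group from the acetal carbon and desilylation would aromatise the adduct to A6, with OH on C3 and the former enol ether as OMe on C1.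
- In its favour: ring A and the OMe/OH differentiation are created in one step, so neither selective protection nor late methylation is needed, which is better than the chosen plan. The polarised partners should give one regioisomer. Two bonds and one ring are formed, equal to the chosen key step. A6 is one deprotection from 16, a shorter endgame (better).
- Against it: A7 is a moisture-sensitive ketene acetal made from a chain-bearing β-keto ester as a mixture of geometric isomers, and its substituted reacting terminus slows the addition. Aromatisation can take the other course (loss of the silyloxy group, giving OMe on C3) or the C1 enol ether can hydrolyse. A8 is a polymerisable acceptor. Debenzylation again meets the diaryl ketone (equal to step 10).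
- Comparison: structurally the most elegant answer to the oxygen-differentiation problem, where the chosen plan relies on an oxygen pattern bought with 4. Mechanistically it is a normal-demand cycloaddition with a fragile diene, against an inverse-demand one with a stable styrene. The step count is possibly equal or lower, at the price of less robust intermediates.

Key step: step 9

Assumption: ring A locants C1–C6, C7 for the ketone carbon and Ca–Cb–Cc for the chain are used as defined above; 1, 4 and the reagents written over the arrows are taken as purchasable.

Step 1
Reactants: 1 4-hydroxybenzaldehyde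
Product: 2 4-(methoxymethoxy)benzaldehyde
Conditions: MOMCl, K2CO3, acetone, 0 °C → rt
Reagents that add atoms: chloromethyl methyl ether, COCCl
Why: Williamson-type O-alkylation; the phenoxide (acidified by the para formyl group) displaces chloride from the α-chloro ether and the aldehyde is inert to K2CO3.

Step 2
Reactants: 2 4-(methoxymethoxy)benzaldehyde
Product: 3 1-ethenyl-4-(methoxymethoxy)benzene
Conditions: Ph3PCH3Br, KOt-Bu, THF, 0 °C → rt
Reagents that add atoms: methyltriphenylphosphonium bromide, C[P+](c1ccccc1)(c1ccccc1)c1ccccc1.[Br-]
Why: Wittig methylenation with the non-stabilised ylide made in the flask; the MOM acetal is stable to alkoxide and a terminal alkene raises no stereochemical issue (store cold with BHT).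

Step 3
Reactants: 4 5-bromo-2,4-dihydroxybenzaldehyde
Product: 5 5-bromo-2-hydroxy-4-(methoxymethoxy)benzaldehyde
Conditions: MOMCl (1.05 equiv), K2CO3 (1.1 equiv), acetone, 0 °C → rt
Reagents that add atoms: chloromethyl methyl ether, COCCl
Why: Site-selective Williamson O-alkylation; the hydroxyl para to the formyl group is the more acidic and is free, while the ortho hydroxyl is locked in a hydrogen bond to C=O, so one equivalent of electrophile with a weak base should cap only the future C3 oxygen.

Step 4
Reactants: 5 5-bromo-2-hydroxy-4-(methoxymethoxy)benzaldehyde
Product: 6 4-bromo-2-(hydroxymethyl)-5-(methoxymethoxy)phenol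
Conditions: NaBH4, THF–MeOH, 0 °C; work-up at pH 6–7
Reagents that add atoms: none
Why: Borohydride reduction of the aldehyde to the primary benzylic alcohol; aryl bromide and acetal are inert, and neutral work-up avoids ionisation of the electron-rich ortho-hydroxybenzyl alcohol, which is carried on crude.

Step 5
Reactants: 6 4-bromo-2-(hydroxymethyl)-5-(methoxymethoxy)phenol
Product: 7 tert-butyl{[5-bromo-2-{[tert-butyl(dimethyl)silyl]oxy}-4-(methoxymethoxy)phenyl]methoxy}dimethylsilane
Conditions: TBSCl (2.5 equiv), imidazole, DMF, rt
Reagents that add atoms: tert-butyldimethylsilyl chloride, CC(C)(C)[Si](C)(C)Cl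
Why: Imidazole-promoted silylation of phenol and primary alcohol in one operation; both groups later leave together with fluoride, and the aryl silyl ether lies para to bromine, so no silyl shift from oxygen to carbon is possible after metalation.

Step 6
Reactants: 7 tert-butyl{[5-bromo-2-{[tert-butyl(dimethyl)silyl]oxy}-4-(methoxymethoxy)phenyl]methoxy}dimethylsilane; 2 4-(methoxymethoxy)benzaldehyde
Product: 9 rac-[4-{[tert-butyl(dimethyl)silyl]oxy}-5-({[tert-butyl(dimethyl)silyl]oxy}methyl)-2-(methoxymethoxy)phenyl][4-(methoxymethoxy)phenyl]methanol, via aryllithium 8 (not isolated)
Conditions: n-BuLi (1.05 equiv), THF, −78 °C; then 2 (1.2 equiv), −78 → 0 °C; H2O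
Reagents that add atoms: none
Why: Bromine–lithium exchange, much faster than deprotonation at −78 °C and assisted by the ortho MOM oxygen, then 1,2-addition to the non-enolisable aldehyde; the carbinol stereocentre forms racemic without control and is removed by the oxidation in step 7.

Step 7
Reactants: 9 rac-[4-{[tert-butyl(dimethyl)silyl]oxy}-5-({[tert-butyl(dimethyl)silyl]oxy}methyl)-2-(methoxymethoxy)phenyl][4-(methoxymethoxy)phenyl]methanol
Product: 10 [4-{[tert-butyl(dimethyl)silyl]oxy}-5-({[tert-butyl(dimethyl)silyl]oxy}methyl)-2-(methoxymethoxy)phenyl][4-(methoxymethoxy)phenyl]methanone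
Conditions: MnO2 (10 equiv), CH2Cl2, rt
Reagents that add atoms: none
Why: MnO2 oxidation of a doubly benzylic secondary alcohol, the only free hydroxyl in 9, to the diaryl ketone; silyl ethers and acetals are untouched, and the primary benzylic oxygen is masked for exactly this step.

Step 8
Reactants: 10 [4-{[tert-butyl(dimethyl)silyl]oxy}-5-({[tert-butyl(dimethyl)silyl]oxy}methyl)-2-(methoxymethoxy)phenyl][4-(methoxymethoxy)phenyl]methanone
Product: 11 [4-hydroxy-5-(hydroxymethyl)-2-(methoxymethoxy)phenyl][4-(methoxymethoxy)phenyl]methanone
Conditions: TBAF (2.2 equiv), AcOH (2.2 equiv), THF, 0 °C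
Reagents that add atoms: none
Why: Fluoride-mediated desilylation of the aryl and the alkyl silyl ether, driven by the Si–F bond; acetic acid buffers the phenoxide and alkoxide so the sensitive ortho-hydroxybenzyl alcohol is not held in basic solution, and MOM ethers are inert to fluoride.

Step 9
Reactants: 11 [4-hydroxy-5-(hydroxymethyl)-2-(methoxymethoxy)phenyl][4-(methoxymethoxy)phenyl]methanone; 3 1-ethenyl-4-(methoxymethoxy)benzene
Product: 13 rac-{7-(methoxymethoxy)-2-[4-(methoxymethoxy)phenyl]-3,4-dihydro-2H-chromen-6-yl}[4-(methoxymethoxy)phenyl]methanone, via ortho-quinone methide 12 (not isolated)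
Conditions: 3 (4 equiv), BHT (5 mol %), o-xylene, 160 °C, sealed tube
Reagents that add atoms: none
Why: On heating, 11 should lose water through a hydrogen-bonded six-membered transition state between the C1 hydroxyl and the benzylic hydroxyl to give the ortho-quinone methide 12, whose heterodiene O=C1–C6=Ca is made more electron-poor by the para C7 carbonyl; the reaction type is the known inverse-electron-demand hetero-Diels–Alder addition of thermally generated ortho-quinone methides to electron-rich styrenes, which gives flavans. The donor-substituted alkene of 3 adds in a concerted but asynchronous [4+2] cycloaddition in which the Ca–Cb bond runs ahead of the O–Cc bond, and rearomatisation of ring A drives the step. The dihydropyran ring is closed by this intermolecular cycloaddition itself, both ring bonds forming in one six-membered transition state, not by a separate cyclisation. The 2-aryl (not 3-aryl) orientation follows from pairing the largest LUMO coefficient of 12 at Ca with the largest HOMO coefficient of 3 at its terminal carbon, equivalently from the benzylic, oxygen-stabilised positive charge that develops at Cc. The new stereocentre at C2 of the chroman forms without any controlling element, so 13 is racemic, which is acceptable because this carbon becomes a methylene group in step 10. Chemoselectivity rests on the substrate and the conditions: the C3 oxygen is capped, so no para-quinone methide tautomer or second phenol competes, the ketone has no α-hydrogen, and the excess of 3 with a radical inhibitor should outrun self-condensation of 12 and suppress polymerisation. Re-addition of water to 12 only returns 11 and does not divert material.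

Step 10
Reactants: 13 rac-{7-(methoxymethoxy)-2-[4-(methoxymethoxy)phenyl]-3,4-dihydro-2H-chromen-6-yl}[4-(methoxymethoxy)phenyl]methanone
Product: 14 [4-hydroxy-2-(methoxymethoxy)-5-{3-[4-(methoxymethoxy)phenyl]propyl}phenyl][4-(methoxymethoxy)phenyl]methanone
Conditions: H2 (1–3 bar), Pd/C (10 wt % Pd), EtOAc–EtOH, rt
Reagents that add atoms: none
Why: Heterogeneous hydrogenolysis of a benzylic C–O bond; the O–Cc bond is benzylic to the donor-substituted ring C and its oxygen is a vinylogous carboxylate (para to C7=O), so it should cleave like a benzyl ester and erase the stereocentre, while in neutral solvent the hindered, donor-rich diaryl ketone and the MOM acetals should react much more slowly.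

Step 11
Reactants: 14 [4-hydroxy-2-(methoxymethoxy)-5-{3-[4-(methoxymethoxy)phenyl]propyl}phenyl][4-(methoxymethoxy)phenyl]methanone
Product: 15 [4-methoxy-2-(methoxymethoxy)-5-{3-[4-(methoxymethoxy)phenyl]propyl}phenyl][4-(methoxymethoxy)phenyl]methanone
Conditions: MeI, K2CO3, acetone, 50 °C
Reagents that add atoms: iodomethane, CI
Why: Williamson O-methylation of the single free phenol (acidified by the para carbonyl), so no site selectivity is required; the ketone has no α-hydrogen and acetals are stable to base.

Step 12
Reactants: 15 [4-methoxy-2-(methoxymethoxy)-5-{3-[4-(methoxymethoxy)phenyl]propyl}phenyl][4-(methoxymethoxy)phenyl]methanone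
Product: 16 {2-hydroxy-5-[3-(4-hydroxyphenyl)propyl]-4-methoxyphenyl}(4-hydroxyphenyl)methanone
Conditions: HCl (3 M aq), MeOH, 50 °C
Reagents that add atoms: none
Why: Acid-catalysed acetal exchange with methanol removes all three MOM groups and traps the one-carbon unit as its dimethyl acetal, away from the electron-rich rings; the aryl methyl ether and the ketone are stable to dilute HCl.

## Compound list

1 | 4-hydroxybenzaldehyde | O=Cc1ccc(O)cc1 | starting material
2 | 4-(methoxymethoxy)benzaldehyde | COCOc1ccc(C=O)cc1 | intermediate
3 | 1-ethenyl-4-(methoxymethoxy)benzene | C=Cc1ccc(OCOC)cc1 | intermediate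
4 | 5-bromo-2,4-dihydroxybenzaldehyde | O=Cc1cc(Br)c(O)cc1O | starting material
5 | 5-bromo-2-hydroxy-4-(methoxymethoxy)benzaldehyde | O=Cc1cc(Br)c(OCOC)cc1O | intermediate
6 | 4-bromo-2-(hydroxymethyl)-5-(methoxymethoxy)phenol | OCc1cc(Br)c(OCOC)cc1O | intermediate
7 | tert-butyl{[5-bromo-2-{[tert-butyl(dimethyl)silyl]oxy}-4-(methoxymethoxy)phenyl]methoxy}dimethylsilane | CC(C)(C)[Si](C)(C)OCc1cc(Br)c(OCOC)cc1O[Si](C)(C)C(C)(C)C | intermediate
8 | [4-{[tert-butyl(dimethyl)silyl]oxy}-5-({[tert-butyl(dimethyl)silyl]oxy}methyl)-2-(methoxymethoxy)phenyl]lithium | [Li]c1cc(CO[Si](C)(C)C(C)(C)C)c(O[Si](C)(C)C(C)(C)C)cc1OCOC | intermediate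
9 | rac-[4-{[tert-butyl(dimethyl)silyl]oxy}-5-({[tert-butyl(dimethyl)silyl]oxy}methyl)-2-(methoxymethoxy)phenyl][4-(methoxymethoxy)phenyl]methanol (racemic) | OC(c1ccc(OCOC)cc1)c1cc(CO[Si](C)(C)C(C)(C)C)c(O[Si](C)(C)C(C)(C)C)cc1OCOC | intermediate
10 | [4-{[tert-butyl(dimethyl)silyl]oxy}-5-({[tert-butyl(dimethyl)silyl]oxy}methyl)-2-(methoxymethoxy)phenyl][4-(methoxymethoxy)phenyl]methanone | O=C(c1ccc(OCOC)cc1)c1cc(CO[Si](C)(C)C(C)(C)C)c(O[Si](C)(C)C(C)(C)C)cc1OCOC | intermediate
11 | [4-hydroxy-5-(hydroxymethyl)-2-(methoxymethoxy)phenyl][4-(methoxymethoxy)phenyl]methanone | O=C(c1ccc(OCOC)cc1)c1cc(CO)c(O)cc1OCOC | intermediate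
12 | 4-[4-(methoxymethoxy)benzoyl]-3-(methoxymethoxy)-6-methylidenecyclohexa-2,4-dien-1-one | C=C1C=C(C(=O)c2ccc(OCOC)cc2)C(OCOC)=CC1=O | intermediate
13 | rac-{7-(methoxymethoxy)-2-[4-(methoxymethoxy)phenyl]-3,4-dihydro-2H-chromen-6-yl}[4-(methoxymethoxy)phenyl]methanone (racemic) | O=C(c1ccc(OCOC)cc1)c1cc2c(cc1OCOC)OC(c1ccc(OCOC)cc1)CC2 | intermediate
14 | [4-hydroxy-2-(methoxymethoxy)-5-{3-[4-(methoxymethoxy)phenyl]propyl}phenyl][4-(methoxymethoxy)phenyl]methanone | O=C(c1ccc(OCOC)cc1)c1cc(CCCc2ccc(OCOC)cc2)c(O)cc1OCOC | intermediate
15 | [4-methoxy-2-(methoxymethoxy)-5-{3-[4-(methoxymethoxy)phenyl]propyl}phenyl][4-(methoxymethoxy)phenyl]methanone | COc1cc(OCOC)c(C(=O)c2ccc(OCOC)cc2)cc1CCCc1ccc(OCOC)cc1 | intermediate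
16 | {2-hydroxy-5-[3-(4-hydroxyphenyl)propyl]-4-methoxyphenyl}(4-hydroxyphenyl)methanone | COc1cc(O)c(C(=O)c2ccc(O)cc2)cc1CCCc1ccc(O)cc1 | target

Total step count: 12. Longest linear sequence: 10 steps (steps 3 to 12, from 4); the two-step branch from 1 (steps 1 and 2) supplies both 2 and 3.

Least certain steps:

Step 9 (key step). Thermal dehydration may be slow, so that self-condensation of the quinone methide (C-alkylation of a second molecule at C2 between the two oxygens, or O-alkylation of its phenol) and thermal polymerisation of the styrene outrun the cycloaddition. Partial thermal loss of the C3 MOM group would not be harmful, because the chelated hydroxyl it leaves is the slowest to methylate and is freed in step 12 anyway. Fallback, setting out from 10 and returning at 13: generate the same quinone methide at low temperature by fluoride-triggered 1,4-elimination. PPTS in MeOH should remove only the alkyl silyl ether (aryl silyl ethers resist mild acid) to give [4-{[tert-butyl(dimethyl)silyl]oxy}-5-(hydroxymethyl)-2-(methoxymethoxy)phenyl][4-(methoxymethoxy)phenyl]methanone F1. Ac2O–pyridine would convert this into {2-{[tert-butyl(dimethyl)silyl]oxy}-4-(methoxymethoxy)-5-[4-(methoxymethoxy)benzoyl]phenyl}methyl acetate F2. CsF in MeCN at 25–60 °C with excess 3 would then cleave the aryl silyl ether, the phenoxide would expel acetate to give 12, and cycloaddition would deliver 13.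

Step 10. Cleavage of the cyclic benzylic ether may be incomplete under mild conditions, and forcing conditions (acid, heat, pressure) invite hydrogenation of the diaryl ketone to the carbinol and on to the diarylmethane, or loss of MOM groups. Fallback, setting out from 13 and returning at 14: a dissolving-metal (Birch-type) cleavage, Li in NH3–THF at −78 °C with excess metal destroyed by isoprene before NH4Cl is added. This should break the O–Cc bond by electron transfer and take the ketone only as far as the alkoxide, giving rac-4-{hydroxy[4-(methoxymethoxy)phenyl]methyl}-5-(methoxymethoxy)-2-{3-[4-(methoxymethoxy)phenyl]propyl}phenol F3. MnO2 in CH2Cl2 would re-oxidise this para-hydroxybenzhydrol to the ketone 14.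

Step 6. Proton transfer may compete with exchange (lithiation at C2 between the two oxygens, or migration of lithium there on warming), and the aryllithium may be butylated by the 1-bromobutane formed. Either lowers conversion to the carbinol. Fallback, setting out from 7 and returning at 10: a palladium-catalysed carbonylative Suzuki–Miyaura coupling of 7 with [4-(methoxymethoxy)phenyl]boronic acid (CO 5 bar, Pd(OAc)2, di(1-adamantyl)-n-butylphosphine, K2CO3, toluene, 100 °C). This avoids the organolithium and the oxidation of step 7 and gives the ketone 10 directly; no new intermediate is made.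

Step 3. Both hydroxyls may be alkylated, or conversion may stall at one equivalent of electrophile, giving mixtures that are tedious to separate. Fallback, setting out from 4 and returning at 5: alkylate both hydroxyls on purpose (MOMCl in excess, i-Pr2NEt, CH2Cl2) to give 5-bromo-2,4-bis(methoxymethoxy)benzaldehyde F4. Then remove only the acetal ortho to the formyl group with dilute HCl in MeOH at rt; the neighbouring carbonyl oxygen assists cleavage through a hydrogen bond to the departing phenol, so this acetal should go first and leave 5.

## Further compounds

F1 | step 9 | [4-{[tert-butyl(dimethyl)silyl]oxy}-5-(hydroxymethyl)-2-(methoxymethoxy)phenyl][4-(methoxymethoxy)phenyl]methanone | O=C(c1ccc(OCOC)cc1)c1cc(CO)c(O[Si](C)(C)C(C)(C)C)cc1OCOC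
F2 | step 9 | {2-{[tert-butyl(dimethyl)silyl]oxy}-4-(methoxymethoxy)-5-[4-(methoxymethoxy)benzoyl]phenyl}methyl acetate | CC(=O)OCc1cc(C(=O)c2ccc(OCOC)cc2)c(OCOC)cc1O[Si](C)(C)C(C)(C)C
F3 | step 10 | rac-4-{hydroxy[4-(methoxymethoxy)phenyl]methyl}-5-(methoxymethoxy)-2-{3-[4-(methoxymethoxy)phenyl]propyl}phenol (racemic) | OC(c1ccc(OCOC)cc1)c1cc(CCCc2ccc(OCOC)cc2)c(O)cc1OCOC
F0 | step 6 | none | none
F4 | step 3 | 5-bromo-2,4-bis(methoxymethoxy)benzaldehyde | O=Cc1cc(Br)c(OCOC)cc1OCOC
A1 | alternative 1 | [2-(benzyloxy)-5-{3-[4-(benzyloxy)phenyl]propyl}-4-methoxyphenyl][4-(benzyloxy)phenyl]methanone | COc1cc(OCc2ccccc2)c(C(=O)c2ccc(OCc3ccccc3)cc2)cc1CCCc1ccc(OCc2ccccc2)cc1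
A2 | alternative 1 | 1-(benzyloxy)-4-{3-[4-(benzyloxy)phenyl]propyl}-2-iodo-5-methoxybenzene | COc1cc(OCc2ccccc2)c(I)cc1CCCc1ccc(OCc2ccccc2)cc1
A3 | alternative 1 | [4-(benzyloxy)phenyl]boronic acid | OB(O)c1ccc(OCc2ccccc2)cc1
A4 | alternative 2 | 4-[4-(benzyloxy)benzoyl]-6-{3-[4-(benzyloxy)phenyl]propyl}cyclohexane-1,3-dione (mixture of diastereomers) | O=C1CC(=O)C(CCCc2ccc(OCc3ccccc3)cc2)CC1C(=O)c1ccc(OCc2ccccc2)cc1
A5 | alternative 2 | methyl 4-[4-(benzyloxy)benzoyl]-2-{3-[4-(benzyloxy)phenyl]propyl}-5-oxohexanoate (mixture of diastereomers) | COC(=O)C(CCCc1ccc(OCc2ccccc2)cc1)CC(C(C)=O)C(=O)c1ccc(OCc2ccccc2)cc1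
A6 | alternative 3 | [4-(benzyloxy)phenyl](5-{3-[4-(benzyloxy)phenyl]propyl}-2-hydroxy-4-methoxyphenyl)methanone | COc1cc(O)c(C(=O)c2ccc(OCc3ccccc3)cc2)cc1CCCc1ccc(OCc2ccccc2)cc1
A7 | alternative 3 | ({7-[4-(benzyloxy)phenyl]-1,3-dimethoxyhepta-1,3-dien-1-yl}oxy)trimethylsilane (double-bond geometry not defined) | COC(O[Si](C)(C)C)=CC(OC)=CCCCc1ccc(OCc2ccccc2)cc1
A8 | alternative 3 | 1-[4-(benzyloxy)phenyl]prop-2-yn-1-one | C#CC(=O)c1ccc(OCc2ccccc2)cc1
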